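**Plan**

Ring letters: A is the methoxy ring, B the para-phenylene, C the phenol ring and D the unsubstituted meta-phenylene.
Enabling feature: the bridge from C4 of ring B to C1 of ring C is a bond between two benzylic CH2 carbons of equal polarity. It can be cut in the middle into two identical CH2Br ends.
Cuts, in retrosynthetic order: the isopropyl mask on the ring C phenol, the central CH2–CH2 bond of the B–C bridge (opens the 19-membered ring), the ring D–O bond (Ullmann), the ring B–O bond (SNAr), and the D–A bridge (Wittig, then saturation).
Forward order: the D–A bibenzyl is made first, then ring B and ring C are added as benzaldehydes. Both formyl groups are reduced and brominated, and the macrocycle, the only ring formed, closes in the penultimate step.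
Stereochemistry: the target has no stereocentre and no C=C bond, and the alkene geometry from the Wittig step is erased by diimide.

Key step: step 9

Remark: the Wittig stilbene is expected as an E/Z mixture. The E isomer is drawn, and both isomers converge on the same bibenzyl.

**Route**

Step 1
Reactants: 1 3-bromobenzyl bromide
Product: 2 (3-bromobenzyl)triphenylphosphonium bromide
Conditions: PPh3, toluene, reflux; salt filtered off
Reagents that add atoms: triphenylphosphine, c1ccc(cc1)P(c1ccccc1)c1ccccc1
Why: SN2 quaternisation of the phosphine by the benzylic bromide, in which the aryl C–Br bond is inert and the salt should crystallise from toluene.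

Step 2
Reactants: 2 (3-bromobenzyl)triphenylphosphonium bromide; 3 isovanillin
Product: 5 (E/Z)-5-[2-(3-bromophenyl)ethenyl]-2-methoxyphenol, via 3-bromobenzylidene(triphenyl)phosphorane 4 (not isolated)
Conditions: KOtBu (2.2 equiv), THF, 0 °C, then 3, 0 °C → rt; 1 M HCl quench
Reagents that add atoms: none
Why: Wittig olefination with a semi-stabilised benzylic ylide; the second equivalent of base holds the phenol as its phenoxide, which sits meta to the formyl group and so cannot deactivate it by conjugation.

Step 3
Reactants: 5 (E/Z)-5-[2-(3-bromophenyl)ethenyl]-2-methoxyphenol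
Product: 6 D–A bibenzyl 5-[2-(3-bromophenyl)ethyl]-2-methoxyphenol
Conditions: TsNHNH2, NaOAc, DME/H2O, reflux
Reagents that add atoms: none
Why: Diimide reduction (concerted syn transfer of two hydrogens to the C=C bond) saturates both stilbene isomers and spares the aryl C–Br bond, which catalytic hydrogenation would endanger.

Step 4
Reactants: 6 5-[2-(3-bromophenyl)ethyl]-2-methoxyphenol; 7 4-fluorobenzaldehyde
Product: 8 4-{5-[2-(3-bromophenyl)ethyl]-2-methoxyphenoxy}benzaldehyde
Conditions: K2CO3, DMF, 120 °C
Reagents that add atoms: none
Why: Nucleophilic aromatic substitution (addition–elimination) of the fluoride para to the formyl group by the phenoxide; without copper the unactivated bromide on ring D stays untouched.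

Step 5
Reactants: 9 3,4-dihydroxybenzaldehyde
Product: 10 3-hydroxy-4-isopropoxybenzaldehyde
Conditions: 2-bromopropane (1.1 equiv), K2CO3 (1.0 equiv), DMF, 50 °C
Reagents that add atoms: 2-bromopropane, CC(C)Br
Why: Base-limited Williamson etherification; the 4-OH, para to the formyl group, is the more acidic hydroxyl, so one equivalent of base should form mainly the 4-phenoxide and direct alkylation there.

Step 6
Reactants: 8 4-{5-[2-(3-bromophenyl)ethyl]-2-methoxyphenoxy}benzaldehyde; 10 3-hydroxy-4-isopropoxybenzaldehyde
Product: 11 open-chain dialdehyde 3-(3-{2-[3-(4-formylphenoxy)-4-methoxyphenyl]ethyl}phenoxy)-4-isopropoxybenzaldehyde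
Conditions: CuI (cat.), N,N-dimethylglycine (cat.), Cs2CO3, 1,4-dioxane, 100 °C, argon
Reagents that add atoms: none
Why: Ligand-accelerated Ullmann diaryl ether synthesis with monovalent copper; the only C–Br bond lies on ring D, the only OH is that of 10, and the tertiary amino acid ligand cannot condense with the aldehydes.

Step 7
Reactants: 11 open-chain dialdehyde
Product: 12 open-chain diol (both CHO groups converted to CH2OH)
Conditions: NaBH4, MeOH/THF, 0 °C → rt
Reagents that add atoms: none
Why: Borohydride reduction of both aromatic aldehydes in one operation; the aryl and alkyl ethers are inert to hydride.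

Step 8
Reactants: 12 open-chain diol
Product: 13 open-chain bis(benzyl bromide) (CH2Br on C4 of ring B and on C1 of ring C, phenol as isopropyl ether)
Conditions: PBr3, CH2Cl2, 0 °C; short aqueous work-up, used without chromatography
Reagents that add atoms: phosphorus tribromide, BrP(Br)Br
Why: Both benzylic alcohols are activated as phosphite esters and displaced by bromide (SN2); at 0 °C the ethers should survive, and prompt use avoids self-alkylation of the electron-rich benzyl bromides.

Step 9
Reactants: 13 open-chain bis(benzyl bromide)
Product: 14 isopropyl-protected 19-membered macrocycle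
Conditions: Na sand (excess), tetraphenylethene (cat.), THF, rt until deep red, then −78 °C, 13 in THF added slowly by syringe pump (high dilution), argon
Reagents that add atoms: none
Why: Sodium charges tetraphenylethene to its soluble, deep red anions, which hand one electron to a C–Br bond of 13; the benzyl radical left after loss of bromide takes a second electron, and the resulting benzyl anion displaces the bromide at the far end of the same chain by SN2 (collapse of a benzyl radical pair would make the same bond). This is an intramolecular Wurtz coupling, the reaction type established for closing [2.n]cyclophanes and macrocyclic bis(bibenzyl) ethers from bis(benzyl bromides). The one ring formed is the 19-membered macrocycle, closed end to end (19-exo-tet in the anionic pathway) between the CH2 on C4 of ring B and the CH2 on C1 of ring C, and no stereocentre arises. Ring closure must outrun chain growth and reduction of a terminus to ArCH3: slow addition keeps the stationary halide concentration minimal, −78 °C slows proton abstraction from the solvent, and the two meta-linked diaryl ethers fold the chain so that its ends can meet. Chemoselectivity rests on reduction potentials, since benzylic C–Br bonds accept electrons from the carrier readily while the diaryl ethers, the methyl and isopropyl ethers and the arenes lie beyond its reach. Because both ends carry the same functional group, either may be reduced first without changing the product.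

Step 10
Reactants: 14 isopropyl-protected macrocycle
Product: 15 target macrocycle CNP0132125.0
Conditions: BCl3 (1 M in CH2Cl2), CH2Cl2, −78 → 0 °C; H2O quench
Reagents that add atoms: none
Why: Lewis acid ether cleavage; after coordination of BCl3 the O–CH(CH3)2 bond ionises towards a secondary cation far faster than chloride can attack the O–CH3 bond by SN2, which is the known basis for removing aryl isopropyl ethers beside aryl methyl ethers.

**Compound list**

1 | 3-bromobenzyl bromide | BrCc1cccc(Br)c1 | starting material
2 | (3-bromobenzyl)triphenylphosphonium bromide | [Br-].Brc1cccc(C[P+](c2ccccc2)(c2ccccc2)c2ccccc2)c1 | intermediate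
3 | isovanillin (3-hydroxy-4-methoxybenzaldehyde) | COc1ccc(C=O)cc1O | starting material
4 | 3-bromobenzylidene(triphenyl)phosphorane | Brc1cccc(C=P(c2ccccc2)(c2ccccc2)c2ccccc2)c1 | intermediate
5 | (E/Z)-5-[2-(3-bromophenyl)ethenyl]-2-methoxyphenol (E isomer drawn) | COc1ccc(/C=C/c2cccc(Br)c2)cc1O | intermediate
6 | 5-[2-(3-bromophenyl)ethyl]-2-methoxyphenol | COc1ccc(CCc2cccc(Br)c2)cc1O | intermediate
7 | 4-fluorobenzaldehyde | O=Cc1ccc(F)cc1 | starting material
8 | 4-{5-[2-(3-bromophenyl)ethyl]-2-methoxyphenoxy}benzaldehyde | COc1ccc(CCc2cccc(Br)c2)cc1Oc1ccc(C=O)cc1 | intermediate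
9 | 3,4-dihydroxybenzaldehyde | O=Cc1ccc(O)c(O)c1 | starting material
10 | 3-hydroxy-4-isopropoxybenzaldehyde | CC(C)Oc1ccc(C=O)cc1O | intermediate
11 | 3-(3-{2-[3-(4-formylphenoxy)-4-methoxyphenyl]ethyl}phenoxy)-4-isopropoxybenzaldehyde | COc1ccc(CCc2cccc(Oc3cc(C=O)ccc3OC(C)C)c2)cc1Oc1ccc(C=O)cc1 | intermediate
12 | [3-(3-{2-[3-(4-(hydroxymethyl)phenoxy)-4-methoxyphenyl]ethyl}phenoxy)-4-isopropoxyphenyl]methanol | COc1ccc(CCc2cccc(Oc3cc(CO)ccc3OC(C)C)c2)cc1Oc1ccc(CO)cc1 | intermediate
13 | 4-(bromomethyl)-2-(3-{2-[3-(4-(bromomethyl)phenoxy)-4-methoxyphenyl]ethyl}phenoxy)-1-isopropoxybenzene | COc1ccc(CCc2cccc(Oc3cc(CBr)ccc3OC(C)C)c2)cc1Oc1ccc(CBr)cc1 | intermediate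
14 | isopropyl-protected 19-membered bis(bibenzyl) diether macrocycle | COc1ccc2cc1Oc1ccc(cc1)CCc1ccc(OC(C)C)c(c1)Oc1cccc(c1)CC2 | intermediate
15 | CNP0132125.0 (free phenol on ring C, methyl ether on ring A) | COc1ccc2cc1Oc1ccc(cc1)CCc1ccc(O)c(c1)Oc1cccc(c1)CC2 | target

**Step count**

Total step count: 10
Longest linear sequence: 9 steps (1 → 2 → 5 → 6 → 8 → 11 → 12 → 13 → 14 → 15); step 5 is a one-step side branch.

**Steps most likely to fail**

Step 9. Chain growth to oligomers, or reduction of one terminus to a methyl group, may outpace ring closure. The labile dibromide may also degrade during the long addition. The fallback sets out from dialdehyde 11 and joins the same two carbons at the carbonyl oxidation level. An intramolecular McMurry coupling with low-valent titanium (TiCl4, Zn, pyridine, THF, reflux, high dilution) should give the macrocyclic stilbene F1. It is drawn as the Z isomer, and either geometry serves. Hydrogenation of its C=C bond (H2, Pd/C, EtOAc, rt) comes back to the route at 14.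

Step 6. The hindered, electron-poor phenoxide may couple only sluggishly with the unactivated aryl bromide. At the temperature required, hydrodebromination and aryloxide exchange at the formyl-activated ring B may compete. The fallback reverses the polarity of ring D and forms the ether oxidatively at room temperature. Setting out from 8, a Miyaura borylation (B2pin2, PdCl2(dppf), KOAc, dioxane, 80 °C) should give the pinacol boronate F2. Oxidative removal of the diol (NaIO4, NH4OAc, acetone/H2O, rt) then gives the boronic acid F3. A Chan–Lam coupling of F3 with phenol 10, mediated by divalent copper (Cu(OAc)2, pyridine, 4 Å molecular sieves, CH2Cl2, air, rt), comes back to the route at 11.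

Step 2. Formation of the poorly soluble phenoxide of 3 may lower the reactivity of the aldehyde, and proton transfer to the ylide may stall the conversion. The fallback masks the phenol. Setting out from 3, silylation (TBSCl, imidazole, DMF, rt) should give the silyl ether F4. Wittig reaction of F4 with ylide 4, generated from 2 with one equivalent of KOtBu in THF, gives the silylated stilbene F5. Desilylation with Bu4NF in THF at 0 °C comes back to the route at 5.

**Further compounds**

F1 | step 9 | isopropyl-protected macrocycle with a (Z)-CH=CH bridge between rings B and C | COc1ccc2cc1Oc1ccc(cc1)/C=C\c1ccc(OC(C)C)c(c1)Oc1cccc(c1)CC2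
F2 | step 6 | 4-(2-methoxy-5-{2-[3-(4,4,5,5-tetramethyl-1,3,2-dioxaborolan-2-yl)phenyl]ethyl}phenoxy)benzaldehyde | COc1ccc(CCc2cccc(B3OC(C)(C)C(C)(C)O3)c2)cc1Oc1ccc(C=O)cc1
F3 | step 6 | (3-{2-[3-(4-formylphenoxy)-4-methoxyphenyl]ethyl}phenyl)boronic acid | COc1ccc(CCc2cccc(B(O)O)c2)cc1Oc1ccc(C=O)cc1
F4 | step 2 | 3-(tert-butyldimethylsilyloxy)-4-methoxybenzaldehyde | COc1ccc(C=O)cc1O[Si](C)(C)C(C)(C)C
F5 | step 2 | tert-butyl{5-[2-(3-bromophenyl)ethenyl]-2-methoxyphenoxy}dimethylsilane (E isomer drawn) | COc1ccc(/C=C/c2cccc(Br)c2)cc1O[Si](C)(C)C(C)(C)C
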